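**Plan**

Numbering: the formyl-bearing dihydrobenzofuran is O1, C2, C3, C3a–C7a; the second one is O1′, C2′, C3′, C3a′–C7a′.

- Cuts: the four O–CH3 bonds and C5–CHO (from C5–Br) go first. The resorcinol ring C3a′–C7a′ is then cut at C3a′–C4′, C7′–C7a′ and O1′–C7a′. This works because C4′, meta to both O1′ and the C6′ hydroxyl, is the β-carbon of a cyclohexane-1,3-dione whose C7a′ carbonyl can be a γ-lactone carbonyl. The cut gives lactone 10 and enone 20.
- Lactone 10 is cut at C2′–C3′ (allylboration); enone 20 at its C=C (Wittig) and at C2–C3 (carbene C–H insertion).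
- Forward ring order: γ-lactone (the later O1′ ring), then ring O1–C7a, then the carbocycle C3a′–C7a′ by Michael–Claisen annulation with reclosure of O1′, then aromatisation, formylation and demethylation.
- Stereochemistry: C2′ and C3′ come from an anti-selective, phosphoric-acid-catalysed allylboration. C2 comes from a chiral dirhodium catalyst and C3 from epimerisation to trans. The annulation creates no lasting stereocentre.

Key step: step 11

Assumption: (R)-TRIP in step 2 and Rh2(S-PTTL)4 in step 8 are taken to induce the same sense as with benzaldehyde and with the parent benzyl ether (1R carbinol; 2R at the new ring carbon); if either sense is opposite, the mirror-image catalyst is used.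

**Step 1**
Reactants: 1 3,5-dimethoxystyrene; 2 allylboronic acid pinacol ester
Product: 3 (E)-2-[3-(3,5-dimethoxyphenyl)prop-2-en-1-yl]-4,4,5,5-tetramethyl-1,3,2-dioxaborolane
Conditions: second-generation Grubbs catalyst RuCl2(=CHPh)(PCy3)(H2IMes) (3 mol %), CH2Cl2, 40 °C
Reagents that add atoms: none
Why: Olefin cross-metathesis of a styrene with an allylboronate is an established entry to cinnamyl-type boronates, and the E isomer should dominate as the thermodynamically favoured product.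

**Step 2**
Reactants: 3 (E)-cinnamyl-type boronate; 4 4-methoxybenzaldehyde
Product: 6 (1R,2S)-2-(3,5-dimethoxyphenyl)-1-(4-methoxyphenyl)but-3-en-1-ol, via pinacol borate ester 5 (not isolated)
Conditions: (R)-TRIP [(R)-3,3′-bis(2,4,6-triisopropylphenyl)-1,1′-binaphthyl-2,2′-diyl hydrogen phosphate] (5 mol %), toluene, 4 Å MS, −30 → 0 °C; then H2O
Reagents that add atoms: none
Why: Catalytic asymmetric allylboration; the (E)-boronate reacts through a closed chair transition state (anti product) and the chiral phosphoric acid, bound to a boronate oxygen, selects the aldehyde face, which should set 1R and 2S (the later C2′ and C3′).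

**Step 3**
Reactants: 6 homoallylic alcohol
Product: 8 (1R,2S)-2-(3,5-dimethoxyphenyl)-1-(4-methoxyphenyl)butane-1,4-diol, via bis(9-BBN) adduct 7 (not isolated)
Conditions: 9-BBN (2.5 equiv), THF, 0 °C → rt; then NaOH, H2O2, 0 °C → rt
Reagents that add atoms: hydrogen peroxide, OO
Why: Hydroboration–oxidation with the bulky dialkylborane places boron on the terminal carbon (anti-Markovnikov) and leaves both stereocentres untouched.

**Step 4**
Reactants: 8 diol
Product: 10 (4S,5R)-4-(3,5-dimethoxyphenyl)-5-(4-methoxyphenyl)dihydrofuran-2(3H)-one, via lactol 9 (not isolated)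
Conditions: TEMPO (10 mol %), PhI(OAc)2 (2.5 equiv), CH2Cl2, rt
Reagents that add atoms: none
Why: Oxoammonium-mediated oxidative lactonisation of a 1,4-diol; the primary alcohol is oxidised first, the hydroxy aldehyde closes to the lactol and this is oxidised on, so the anti diol should give the trans lactone without touching a stereocentre.

**Step 5**
Reactants: 11 2-(5-bromo-2-hydroxyphenyl)acetic acid
Product: 12 methyl 2-(5-bromo-2-hydroxyphenyl)acetate
Conditions: MeOH, H2SO4 (cat.), reflux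
Reagents that add atoms: methanol, CO
Why: Fischer esterification; the large excess of methanol keeps the ester open instead of the benzofuranone.

**Step 6**
Reactants: 12 phenol ester; 13 4-methoxybenzyl chloride
Product: 14 methyl 2-{5-bromo-2-[(4-methoxybenzyl)oxy]phenyl}acetate
Conditions: K2CO3, n-Bu4NI (cat.), DMF, rt
Reagents that add atoms: none
Why: Williamson etherification of the phenoxide; the benzylic CH2 installed here later becomes C2 with its 4-methoxyphenyl group.

**Step 7**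
Reactants: 14 arylacetate
Product: 15 methyl 2-{5-bromo-2-[(4-methoxybenzyl)oxy]phenyl}-2-diazoacetate
Conditions: 4-acetamidobenzenesulfonyl azide, DBU, MeCN, 0 °C → rt
Reagents that add atoms: 4-acetamidobenzenesulfonyl azide, CC(=O)Nc1ccc(cc1)S(=O)(=O)N=[N+]=[N-]
Why: Regitz diazo transfer to an arylacetate is the standard preparation of aryldiazoacetates.

**Step 8**
Reactants: 15 aryldiazoacetate
Product: 17 methyl (2R,3R)-5-bromo-2-(4-methoxyphenyl)-2,3-dihydrobenzofuran-3-carboxylate, via cis ester 16 (not isolated)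
Conditions: Rh2(S-PTTL)4 [dirhodium tetrakis(N-phthaloyl-(S)-tert-leucinate)] (1 mol %), toluene, −60 °C; then NaOMe, MeOH, rt
Reagents that add atoms: none
Why: Enantioselective intramolecular 1,5 C–H insertion of the donor/acceptor rhodium carbene into the activated benzylic ether C–H sets C2 (2R) under catalyst control and gives mainly the cis ester, and methoxide then epimerises C3 to the more stable trans ester without touching C2.

**Step 9**
Reactants: 17 trans ester
Product: 18 [(2R,3S)-5-bromo-2-(4-methoxyphenyl)-2,3-dihydrobenzofuran-3-yl]methanol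
Conditions: i-Bu2AlH (2.5 equiv), CH2Cl2, −78 → 0 °C; aq. KNaC4H4O6 work-up
Reagents that add atoms: none
Why: Hydride reduction of the ester to the primary alcohol, which the aryl bromide tolerates; storing the material as the alcohol avoids the epimerisable β-aryloxy aldehyde.

**Step 10**
Reactants: 18 primary alcohol
Product: 20 (E)-4-[(2R,3R)-5-bromo-2-(4-methoxyphenyl)-2,3-dihydrobenzofuran-3-yl]but-3-en-2-one, via aldehyde 19 (not isolated)
Conditions: Dess–Martin periodinane, CH2Cl2, 0 °C → rt; then Ph3P=CHC(O)CH3 (2.5 equiv), rt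
Reagents that add atoms: 1-(triphenylphosphoranylidene)propan-2-one, CC(=O)C=P(c1ccccc1)(c1ccccc1)c1ccccc1
Why: Dess–Martin oxidation followed in the same flask by Wittig olefination with a stabilised, weakly basic ylide should give the E enone; any epimerisation of the aldehyde at C3 returns to the favoured trans arrangement.

**Step 11**
Reactants: 10 trans lactone; 20 enone
Product: 24 (2R,3S)-4-[(2R,3R)-5-bromo-2-(4-methoxyphenyl)-2,3-dihydrobenzofuran-3-yl]-3-(3,5-dimethoxyphenyl)-2-(4-methoxyphenyl)-3,3a,4,5-tetrahydrobenzofuran-6(2H)-one (C3a/C4 epimer mixture), via ketene silyl acetal 21 (not isolated), via silyl enol ether adduct 22 (not isolated), via hydroxy dione 23 (not isolated)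
Conditions: LiN(i-Pr)2, TMSCl, THF, −78 °C; volatiles removed; then 20, HNTf2 (5 mol %), CH2Cl2, −78 °C; then KOt-Bu, THF–t-BuOH, −20 °C → rt; then 1 M HCl; PPTS, toluene, 60 °C
Reagents that add atoms: none
Why: Proposed new method: the lactone is first converted into its 2-silyloxy-4,5-dihydrofuran, whose C3 (the later C3a′) adds to the enone β-carbon (C4′) in a silyl-triflimide-catalysed Mukaiyama–Michael reaction, so the acidic γ-hydrogen at C3 of 20 never meets a base. tert-Butoxide then cleaves the silyl enol ether, and the equilibrating enolates drain through the methyl-side enolate (C7′), which acylates itself on the lactone carbonyl C7a′ (Claisen condensation), releasing the C2′ alkoxide and ending as the stabilised cyclohexane-1,3-dionate; mild acid returns the C2′ hydroxyl to C7a′ with loss of water. The closest known chemistry is the Michael–Claisen (3+3) annulation of malonate or ester enolates with methyl enones to cyclohexane-1,3-diones and the Mukaiyama–Michael addition of lactone ketene silyl acetals; new is the lactone serving as donor and acylating agent in turn, with its ring oxygen relayed into a bicyclic vinylogous ester. The carbocycle closes 6-exo-trig (C7′ onto C7a′) and the oxygen ring recloses by 5-exo-trig hemiketalisation and dehydration, the C6′ carbonyl being out of reach for a five-membered ring. No lasting stereocentre is made: C3a′ and C4′ form as mixtures that vanish on aromatisation, while C2, C3, C2′ and C3′ carry no acidic hydrogen after the Michael stage (and trans at C2′/C3′ is also the thermodynamic outcome should the benzylic C–O bond ionise). The step needs 1,4-addition over 1,2-addition and γ-deprotonation, which the base-free Lewis-acid stage secures, and acylation over retro-Michael cleavage, which the irreversible formation of the dionate secures.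

**Step 12**
Reactants: 24 vinylogous ester
Product: 27 (2R,3R)-4-[(2R,3R)-5-bromo-2-(4-methoxyphenyl)-2,3-dihydrobenzofuran-3-yl]-3-(3,5-dimethoxyphenyl)-2-(4-methoxyphenyl)-2,3-dihydrobenzofuran-6-ol, via α′-selenide 25 (not isolated), via dienone 26 (not isolated)
Conditions: LiN(i-Pr)2, THF, −78 °C; PhSeCl; then H2O2 (30 %), pyridine, CH2Cl2, 0 °C → rt
Reagents that add atoms: none
Why: Reich dehydrogenation; the kinetic α′-enolate (C5′) is selenylated, the selenoxide eliminates syn towards C4′, and the cross-conjugated dienone tautomerises by loss of the C3a′ hydrogen to the phenol, which erases the C3a′/C4′ mixture and avoids oxidants that attack the benzylic ether positions.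

**Step 13**
Reactants: 27 bromo phenol
Product: 29 (2R,3R)-3-[(2R,3R)-3-(3,5-dimethoxyphenyl)-6-hydroxy-2-(4-methoxyphenyl)-2,3-dihydrobenzofuran-4-yl]-2-(4-methoxyphenyl)-2,3-dihydrobenzofuran-5-carbaldehyde, via dilithio species 28 (not isolated)
Conditions: n-BuLi (2.1 equiv), THF, −78 °C; then DMF, −78 → 0 °C; then H2O
Reagents that add atoms: N,N-dimethylformamide, CN(C)C=O
Why: The first equivalent of base forms the lithium phenoxide, bromine–lithium exchange then gives the aryllithium, and formylation with DMF (Bouveault reaction) installs the aldehyde at C5; no carbonyl or acidic C–H competes at −78 °C.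

**Step 14**
Reactants: 29 tetramethyl ether aldehyde
Product: 30 (2R,3R)-3-[(2R,3R)-3-(3,5-dihydroxyphenyl)-6-hydroxy-2-(4-hydroxyphenyl)-2,3-dihydrobenzofuran-4-yl]-2-(4-hydroxyphenyl)-2,3-dihydrobenzofuran-5-carbaldehyde (CNP0318276.1)
Conditions: BBr3 (10 equiv), CH2Cl2, −78 → 0 °C; then MeOH, aq. NaHCO3
Reagents that add atoms: none
Why: Lewis-acid cleavage of aryl methyl ethers is the usual unmasking of permethylated resveratrol-type oligomers; boron complexation makes the aryl groups electron-poor, which should protect the benzylic C–O bonds, and the trans rings are the thermodynamic arrangement.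

**Compound list**

1 | 3,5-dimethoxystyrene | C=Cc1cc(OC)cc(OC)c1 | starting material
2 | allylboronic acid pinacol ester | C=CCB1OC(C)(C)C(C)(C)O1 | starting material
3 | (E)-2-[3-(3,5-dimethoxyphenyl)prop-2-en-1-yl]-4,4,5,5-tetramethyl-1,3,2-dioxaborolane | COc1cc(/C=C/CB2OC(C)(C)C(C)(C)O2)cc(OC)c1 | intermediate
4 | 4-methoxybenzaldehyde | COc1ccc(C=O)cc1 | starting material
5 | 2-{[(1R,2S)-2-(3,5-dimethoxyphenyl)-1-(4-methoxyphenyl)but-3-en-1-yl]oxy}-4,4,5,5-tetramethyl-1,3,2-dioxaborolane (not isolated) | C=C[C@@H](c1cc(OC)cc(OC)c1)[C@H](c1ccc(OC)cc1)OB1OC(C)(C)C(C)(C)O1 | intermediate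
6 | (1R,2S)-2-(3,5-dimethoxyphenyl)-1-(4-methoxyphenyl)but-3-en-1-ol | C=C[C@@H](c1cc(OC)cc(OC)c1)[C@H](c1ccc(OC)cc1)O | intermediate
7 | 9-{[(1R,2S)-4-(9-borabicyclo[3.3.1]nonan-9-yl)-2-(3,5-dimethoxyphenyl)-1-(4-methoxyphenyl)butyl]oxy}-9-borabicyclo[3.3.1]nonane (not isolated) | C(CB1C2CCCC1CCC2)[C@@H](c1cc(OC)cc(OC)c1)[C@H](c1ccc(OC)cc1)OB1C2CCCC1CCC2 | intermediate
8 | (1R,2S)-2-(3,5-dimethoxyphenyl)-1-(4-methoxyphenyl)butane-1,4-diol | OCC[C@@H](c1cc(OC)cc(OC)c1)[C@H](c1ccc(OC)cc1)O | intermediate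
9 | (4S,5R)-4-(3,5-dimethoxyphenyl)-5-(4-methoxyphenyl)tetrahydrofuran-2-ol, anomer mixture (not isolated) | OC1C[C@@H](c2cc(OC)cc(OC)c2)[C@H](c2ccc(OC)cc2)O1 | intermediate
10 | (4S,5R)-4-(3,5-dimethoxyphenyl)-5-(4-methoxyphenyl)dihydrofuran-2(3H)-one | O=C1C[C@@H](c2cc(OC)cc(OC)c2)[C@H](c2ccc(OC)cc2)O1 | intermediate
11 | 2-(5-bromo-2-hydroxyphenyl)acetic acid | OC(=O)Cc1cc(Br)ccc1O | starting material
12 | methyl 2-(5-bromo-2-hydroxyphenyl)acetate | COC(=O)Cc1cc(Br)ccc1O | intermediate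
13 | 4-methoxybenzyl chloride | COc1ccc(CCl)cc1 | starting material
14 | methyl 2-{5-bromo-2-[(4-methoxybenzyl)oxy]phenyl}acetate | COC(=O)Cc1cc(Br)ccc1OCc1ccc(OC)cc1 | intermediate
15 | methyl 2-{5-bromo-2-[(4-methoxybenzyl)oxy]phenyl}-2-diazoacetate | COC(=O)C(=[N+]=[N-])c1cc(Br)ccc1OCc1ccc(OC)cc1 | intermediate
16 | methyl (2R,3S)-5-bromo-2-(4-methoxyphenyl)-2,3-dihydrobenzofuran-3-carboxylate, cis (not isolated) | Brc1ccc2c(c1)[C@H](C(=O)OC)[C@H](c1ccc(OC)cc1)O2 | intermediate
17 | methyl (2R,3R)-5-bromo-2-(4-methoxyphenyl)-2,3-dihydrobenzofuran-3-carboxylate, trans | Brc1ccc2c(c1)[C@@H](C(=O)OC)[C@H](c1ccc(OC)cc1)O2 | intermediate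
18 | [(2R,3S)-5-bromo-2-(4-methoxyphenyl)-2,3-dihydrobenzofuran-3-yl]methanol | Brc1ccc2c(c1)[C@@H](CO)[C@H](c1ccc(OC)cc1)O2 | intermediate
19 | (2R,3R)-5-bromo-2-(4-methoxyphenyl)-2,3-dihydrobenzofuran-3-carbaldehyde (not isolated) | Brc1ccc2c(c1)[C@@H](C=O)[C@H](c1ccc(OC)cc1)O2 | intermediate
20 | (E)-4-[(2R,3R)-5-bromo-2-(4-methoxyphenyl)-2,3-dihydrobenzofuran-3-yl]but-3-en-2-one | Brc1ccc2c(c1)[C@@H](/C=C/C(C)=O)[C@H](c1ccc(OC)cc1)O2 | intermediate
21 | {[(2R,3S)-3-(3,5-dimethoxyphenyl)-2-(4-methoxyphenyl)-2,3-dihydrofuran-5-yl]oxy}trimethylsilane (not isolated) | C[Si](C)(C)OC1=C[C@@H](c2cc(OC)cc(OC)c2)[C@H](c2ccc(OC)cc2)O1 | intermediate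
22 | (4S,5R)-3-{1-[(2R,3R)-5-bromo-2-(4-methoxyphenyl)-2,3-dihydrobenzofuran-3-yl]-3-(trimethylsilyloxy)but-2-en-1-yl}-4-(3,5-dimethoxyphenyl)-5-(4-methoxyphenyl)dihydrofuran-2(3H)-one, epimer mixture (not isolated) | O=C1C(C(C=C(C)O[Si](C)(C)C)[C@@H]2c3cc(Br)ccc3O[C@H]2c2ccc(OC)cc2)[C@@H](c2cc(OC)cc(OC)c2)[C@H](c2ccc(OC)cc2)O1 | intermediate
23 | 5-[(2R,3R)-5-bromo-2-(4-methoxyphenyl)-2,3-dihydrobenzofuran-3-yl]-4-[(1S,2R)-1-(3,5-dimethoxyphenyl)-2-hydroxy-2-(4-methoxyphenyl)ethyl]cyclohexane-1,3-dione, epimer mixture (not isolated) | O=C1CC(=O)CC([C@@H]2c3cc(Br)ccc3O[C@H]2c2ccc(OC)cc2)C1[C@@H](c1cc(OC)cc(OC)c1)[C@H](c1ccc(OC)cc1)O | intermediate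
24 | (2R,3S)-4-[(2R,3R)-5-bromo-2-(4-methoxyphenyl)-2,3-dihydrobenzofuran-3-yl]-3-(3,5-dimethoxyphenyl)-2-(4-methoxyphenyl)-3,3a,4,5-tetrahydrobenzofuran-6(2H)-one, C3a/C4 epimer mixture | Brc1ccc2c(c1)[C@@H](C1CC(=O)C=C3C1[C@@H](c1cc(OC)cc(OC)c1)[C@H](c1ccc(OC)cc1)O3)[C@H](c1ccc(OC)cc1)O2 | intermediate
25 | 5-(phenylselanyl) derivative of 24 (not isolated) | Brc1ccc2c(c1)[C@@H](C1C([Se]c3ccccc3)C(=O)C=C3C1[C@@H](c1cc(OC)cc(OC)c1)[C@H](c1ccc(OC)cc1)O3)[C@H](c1ccc(OC)cc1)O2 | intermediate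
26 | (2R,3S)-4-[(2R,3R)-5-bromo-2-(4-methoxyphenyl)-2,3-dihydrobenzofuran-3-yl]-3-(3,5-dimethoxyphenyl)-2-(4-methoxyphenyl)-3,3a-dihydrobenzofuran-6(2H)-one (not isolated) | Brc1ccc2c(c1)[C@@H](C1=CC(=O)C=C3C1[C@@H](c1cc(OC)cc(OC)c1)[C@H](c1ccc(OC)cc1)O3)[C@H](c1ccc(OC)cc1)O2 | intermediate
27 | (2R,3R)-4-[(2R,3R)-5-bromo-2-(4-methoxyphenyl)-2,3-dihydrobenzofuran-3-yl]-3-(3,5-dimethoxyphenyl)-2-(4-methoxyphenyl)-2,3-dihydrobenzofuran-6-ol | Brc1ccc2c(c1)[C@@H](c1cc(O)cc3c1[C@@H](c1cc(OC)cc(OC)c1)[C@H](c1ccc(OC)cc1)O3)[C@H](c1ccc(OC)cc1)O2 | intermediate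
28 | C5-lithio lithium phenoxide of 27 (not isolated) | [Li]c1ccc2c(c1)[C@@H](c1cc(O[Li])cc3c1[C@@H](c1cc(OC)cc(OC)c1)[C@H](c1ccc(OC)cc1)O3)[C@H](c1ccc(OC)cc1)O2 | intermediate
29 | (2R,3R)-3-[(2R,3R)-3-(3,5-dimethoxyphenyl)-6-hydroxy-2-(4-methoxyphenyl)-2,3-dihydrobenzofuran-4-yl]-2-(4-methoxyphenyl)-2,3-dihydrobenzofuran-5-carbaldehyde | O=Cc1ccc2c(c1)[C@@H](c1cc(O)cc3c1[C@@H](c1cc(OC)cc(OC)c1)[C@H](c1ccc(OC)cc1)O3)[C@H](c1ccc(OC)cc1)O2 | intermediate
30 | (2R,3R)-3-[(2R,3R)-3-(3,5-dihydroxyphenyl)-6-hydroxy-2-(4-hydroxyphenyl)-2,3-dihydrobenzofuran-4-yl]-2-(4-hydroxyphenyl)-2,3-dihydrobenzofuran-5-carbaldehyde | O=Cc1ccc2c(c1)[C@@H](c1cc(O)cc3c1[C@@H](c1cc(O)cc(O)c1)[C@H](c1ccc(O)cc1)O3)[C@H](c1ccc(O)cc1)O2 | target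

**Step count and risks**

Total steps: 14. Longest linear sequence: 10 steps (steps 5–14, from acid 11); the lactone branch (steps 1–4) joins at step 11.

Steps most likely to fail:

1. Step 11 (new method). The conjugate addition joins two congested carbons and may stall. The acid catalyst may isomerise the enone towards the 3-alkylidene/benzofuran series. The tert-butoxide stage may fragment the adduct by retro-Michael cleavage instead of acylating. The fallback uses only known reactions, run one at a time on an open-chain O-silylated ester in place of the lactone; it sets out from homoallylic alcohol 6, uses enone 20 and comes back at 24. Silylation of 6 (TBSOTf, 2,6-lutidine) gives the silyl ether F1. Hydroboration–oxidation (9-BBN; NaOH, H2O2) gives the primary alcohol F2. Oxidation (TEMPO, PhI(OAc)2, MeCN–H2O) gives the carboxylic acid F3, and TMSCHN2 gives the methyl ester F4. LiN(i-Pr)2 and TMSCl give the ketene silyl acetal F5, which adds to 20 with TiCl4 at −78 °C (classical Mukaiyama–Michael addition) to give the δ-keto ester F6. KOt-Bu then closes the cyclohexane-1,3-dione F7 by Claisen condensation with loss of methanol. HF·pyridine removes the silyl group to give hydroxy dione 23, and PPTS closes it to 24.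

2. Step 12. The selenoxide of one C4′ epimer may not reach the syn-periplanar hydrogen, so elimination is incomplete, and electrophilic selenium by-products may attack the electron-rich phenol as it forms. The fallback sets out from 24 and comes back at 27. LiN(i-Pr)2 and TMSCl give the silyl dienol ether F8. Stoichiometric Pd(OAc)2 in MeCN at rt (Saegusa–Ito oxidation through a palladium enolate and β-hydride elimination) then gives dienone 26, which tautomerises to 27.

3. Step 14. The boron-activated aldehyde may condense with the resorcinol rings (Friedel–Crafts hydroxyalkylation) or be converted to a gem-dibromide before all four ethers are cleaved. The fallback reverses the order of unmasking and formylation; it sets out from 27 and comes back at 30. BBr3 on 27, which has no aldehyde, gives the bromo pentaphenol F9. TBSCl and imidazole in DMF give the pentakis(silyl) ether F10. n-BuLi then DMF at −78 °C gives the silylated aldehyde F11, and Et3N·3HF in THF releases 30 under nearly neutral conditions.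

**Further compounds**

F1 | step 11 | tert-butyl{[(1R,2S)-2-(3,5-dimethoxyphenyl)-1-(4-methoxyphenyl)but-3-en-1-yl]oxy}dimethylsilane | C=C[C@@H](c1cc(OC)cc(OC)c1)[C@H](c1ccc(OC)cc1)O[Si](C)(C)C(C)(C)C
F2 | step 11 | (3S,4R)-4-[(tert-butyldimethylsilyl)oxy]-3-(3,5-dimethoxyphenyl)-4-(4-methoxyphenyl)butan-1-ol | OCC[C@@H](c1cc(OC)cc(OC)c1)[C@H](c1ccc(OC)cc1)O[Si](C)(C)C(C)(C)C
F3 | step 11 | (3S,4R)-4-[(tert-butyldimethylsilyl)oxy]-3-(3,5-dimethoxyphenyl)-4-(4-methoxyphenyl)butanoic acid | OC(=O)C[C@@H](c1cc(OC)cc(OC)c1)[C@H](c1ccc(OC)cc1)O[Si](C)(C)C(C)(C)C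
F4 | step 11 | methyl (3S,4R)-4-[(tert-butyldimethylsilyl)oxy]-3-(3,5-dimethoxyphenyl)-4-(4-methoxyphenyl)butanoate | COC(=O)C[C@@H](c1cc(OC)cc(OC)c1)[C@H](c1ccc(OC)cc1)O[Si](C)(C)C(C)(C)C
F5 | step 11 | {[(3S,4R)-4-[(tert-butyldimethylsilyl)oxy]-3-(3,5-dimethoxyphenyl)-1-methoxy-4-(4-methoxyphenyl)but-1-en-1-yl]oxy}trimethylsilane | COC(O[Si](C)(C)C)=C[C@@H](c1cc(OC)cc(OC)c1)[C@H](c1ccc(OC)cc1)O[Si](C)(C)C(C)(C)C
F6 | step 11 | methyl (3S,4R)-2-{1-[(2R,3R)-5-bromo-2-(4-methoxyphenyl)-2,3-dihydrobenzofuran-3-yl]-3-oxobutyl}-4-[(tert-butyldimethylsilyl)oxy]-3-(3,5-dimethoxyphenyl)-4-(4-methoxyphenyl)butanoate, epimer mixture | COC(=O)C(C(CC(C)=O)[C@@H]2c3cc(Br)ccc3O[C@H]2c2ccc(OC)cc2)[C@@H](c1cc(OC)cc(OC)c1)[C@H](c1ccc(OC)cc1)O[Si](C)(C)C(C)(C)C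
F7 | step 11 | 5-[(2R,3R)-5-bromo-2-(4-methoxyphenyl)-2,3-dihydrobenzofuran-3-yl]-4-{(1S,2R)-2-[(tert-butyldimethylsilyl)oxy]-1-(3,5-dimethoxyphenyl)-2-(4-methoxyphenyl)ethyl}cyclohexane-1,3-dione, epimer mixture | O=C1CC(=O)CC([C@@H]2c3cc(Br)ccc3O[C@H]2c2ccc(OC)cc2)C1[C@@H](c1cc(OC)cc(OC)c1)[C@H](c1ccc(OC)cc1)O[Si](C)(C)C(C)(C)C
F8 | step 12 | {[(2R,3S)-4-[(2R,3R)-5-bromo-2-(4-methoxyphenyl)-2,3-dihydrobenzofuran-3-yl]-3-(3,5-dimethoxyphenyl)-2-(4-methoxyphenyl)-2,3,3a,4-tetrahydrobenzofuran-6-yl]oxy}trimethylsilane | Brc1ccc2c(c1)[C@@H](C1C=C(O[Si](C)(C)C)C=C3C1[C@@H](c1cc(OC)cc(OC)c1)[C@H](c1ccc(OC)cc1)O3)[C@H](c1ccc(OC)cc1)O2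
F9 | step 14 | (2R,3R)-4-[(2R,3R)-5-bromo-2-(4-hydroxyphenyl)-2,3-dihydrobenzofuran-3-yl]-3-(3,5-dihydroxyphenyl)-2-(4-hydroxyphenyl)-2,3-dihydrobenzofuran-6-ol | Brc1ccc2c(c1)[C@@H](c1cc(O)cc3c1[C@@H](c1cc(O)cc(O)c1)[C@H](c1ccc(O)cc1)O3)[C@H](c1ccc(O)cc1)O2
F10 | step 14 | pentakis(tert-butyldimethylsilyl) ether of F9 | Brc1ccc2c(c1)[C@@H](c1cc(O[Si](C)(C)C(C)(C)C)cc3c1[C@@H](c1cc(O[Si](C)(C)C(C)(C)C)cc(O[Si](C)(C)C(C)(C)C)c1)[C@H](c1ccc(O[Si](C)(C)C(C)(C)C)cc1)O3)[C@H](c1ccc(O[Si](C)(C)C(C)(C)C)cc1)O2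
F11 | step 14 | pentakis(tert-butyldimethylsilyl) ether of 30 | O=Cc1ccc2c(c1)[C@@H](c1cc(O[Si](C)(C)C(C)(C)C)cc3c1[C@@H](c1cc(O[Si](C)(C)C(C)(C)C)cc(O[Si](C)(C)C(C)(C)C)c1)[C@H](c1ccc(O[Si](C)(C)C(C)(C)C)cc1)O3)[C@H](c1ccc(O[Si](C)(C)C(C)(C)C)cc1)O2
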